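Everything rests on C5 of the 5,6-dihydro-2H-pyran-2-one ring: it bears the dienoate oxygen and sits between C4, the end of the ring Z-enoate, and the O1-bearing stereocentre C6, so it is treated as an aldehyde carbon. Cutting C4–C5 and the C5–O acyl bond gives three pieces: (S)-glyceraldehyde acetonide (C5–C7), methyl propiolate (C2–C4) and (2E,4E,6S)-4,6-dimethyldodeca-2,4-dienoyl chloride. One flask joins them: a ligand-controlled zinc alkynylation forms C4–C5 and the C5 stereocentre, and the zinc alkoxide is acylated before any protic work-up. Semihydrogenation, acid-triggered δ-lactonisation through the C6 oxygen and a C7 oxidation–olefination then complete the target.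

Key step: step 8

Numbering: ring O1, C2 (lactone carbonyl), C3=C4, C5, C6; side chain C7=C8–C9; O5, O6 and O7 are the oxygens on C5, C6 and C7 of the open-chain intermediates (O6 becomes ring O1).
Assumption: Si-face delivery of the alkynyl group to the formyl group of 4 (needed for 5S) is assigned to (S,S)-ProPhenol by analogy with the Re-face sense of the (R,R)-ligand in its zinc alkynylation chemistry; should a first experiment show the reverse, the (R,R)-ligand is used and nothing else changes.
Assumption: compound 1 is taken as a catalogue chemical; it is the 5,6-acetonide of commercial L-gulono-1,4-lactone.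

Step 1
Reactants: 1 5,6-O-isopropylidene-L-gulono-1,4-lactone
Product: 4 (S)-2,2-dimethyl-1,3-dioxolane-4-carbaldehyde, via glyoxylate ester 2 (not isolated), via L-threose acetonide 3 (not isolated)
Conditions: NaIO4 (2.1 equiv), H2O, pH 5.5 held with NaOH, 0 °C → rt; NaCl, CH2Cl2 extraction; distilled and used fresh
Reagents that add atoms: none
Why: Two consecutive periodate glycol cleavages (Malaprade reaction), linked by hydrolysis of glyoxylate ester 2 to α-hydroxy aldehyde 3, excise C1–C3 of the lactone and leave C4 as the formyl group, while the dioxolane stereocentre carries no cleavable diol and is kept unchanged.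

Step 2
Reactants: 5 (R)-3-bromo-2-methylpropan-1-ol; 6 pentylmagnesium bromide
Product: 7 (S)-2-methyloctan-1-ol
Conditions: 6 (3 equiv), Li2CuCl4 (3 mol%), NMP (4 equiv), THF, −20 °C → rt; aq. NH4Cl
Reagents that add atoms: none
Why: Copper-catalysed coupling of a Grignard reagent with a primary alkyl bromide (Kochi–Tamura coupling; the first equivalent of 6 only removes the hydroxyl proton) forms the C–C bond at the carbon next to the stereocentre, so the configuration is retained and only the descriptor changes from R to S.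

Step 3
Reactants: 7 (S)-2-methyloctan-1-ol
Product: 8 (S)-2-methyloctanal
Conditions: TEMPO (10 mol%), PhI(OAc)2 (1.1 equiv), CH2Cl2, rt; used without storage
Reagents that add atoms: none
Why: Oxoammonium-mediated oxidation of a primary alcohol stops at the aldehyde under base-free conditions, so the α-stereocentre should not epimerise.

Step 4
Reactants: 8 (S)-2-methyloctanal; 9 2-(triphenylphosphoranylidene)propanal
Product: 10 (2E,4S)-2,4-dimethyldec-2-enal
Conditions: 9 (1.3 equiv), toluene, 90 °C
Reagents that add atoms: none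
Why: Wittig olefination with a formyl-stabilised ylide should give the E-trisubstituted enal, and the weakly basic ylide leaves the α-stereocentre of 8 alone.

Step 5
Reactants: 10 (2E,4S)-2,4-dimethyldec-2-enal; 11 triethyl phosphonoacetate
Product: 12 ethyl (2E,4E,6S)-4,6-dimethyldodeca-2,4-dienoate
Conditions: 11 (1.3 equiv), NaH (1.2 equiv), THF, 0 °C; then 10, 0 °C → rt
Reagents that add atoms: none
Why: Horner–Wadsworth–Emmons olefination of an enal with the preformed phosphonoacetate anion is reliably E-selective and leaves no free hydride base that could deconjugate the γ-branched enal.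

Step 6
Reactants: 12 ethyl (2E,4E,6S)-4,6-dimethyldodeca-2,4-dienoate
Product: 13 (2E,4E,6S)-4,6-dimethyldodeca-2,4-dienoic acid
Conditions: LiOH·H2O (3 equiv), THF/MeOH/H2O, rt; then 1 M HCl
Reagents that add atoms: lithium hydroxide, [Li+].[OH-]
Why: Saponification by acyl–oxygen cleavage (BAc2) is routine for dienoates, and hydroxide at room temperature is too weak a base to remove the remote allylic C6 hydrogen.

Step 7
Reactants: 13 (2E,4E,6S)-4,6-dimethyldodeca-2,4-dienoic acid
Product: 14 (2E,4E,6S)-4,6-dimethyldodeca-2,4-dienoyl chloride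
Conditions: (COCl)2 (1.5 equiv), DMF (cat.), CH2Cl2, 0 °C → rt; evaporated, used crude
Reagents that add atoms: oxalyl chloride, O=C(Cl)C(=O)Cl
Why: Chloroiminium (Vilsmeier-type) activation converts the acid into its chloride under neutral conditions that do not isomerise the diene.

Step 8
Reactants: 4 (S)-2,2-dimethyl-1,3-dioxolane-4-carbaldehyde; 15 methyl propiolate; 14 (2E,4E,6S)-4,6-dimethyldodeca-2,4-dienoyl chloride
Product: 17 methyl (4S)-4-{[(2E,4E,6S)-4,6-dimethyldodeca-2,4-dienoyl]oxy}-4-[(4S)-2,2-dimethyl-1,3-dioxolan-4-yl]but-2-ynoate, via methylzinc alkoxide 16 (not isolated)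
Conditions: 15 (3.0 equiv), Me2Zn (3.0 equiv), (S,S)-ProPhenol (0.2 equiv), Ph3P=O (0.4 equiv), toluene, 0 °C; 4 (2.0 equiv), 0–4 °C; then 14 (1.0 equiv, limiting), 0 °C → rt; aq. NH4Cl
Reagents that add atoms: none
Why: Me2Zn metallates 15 and, with the ProPhenol ligand, assembles a dinuclear zinc alkynylide in which one zinc binds the formyl oxygen of 4 and the other delivers the alkynyl carbon to the carbonyl, forming C4–C5 and the methylzinc alkoxide 16, which is then acylated at oxygen by 14. The closest known reaction type is the zinc–ProPhenol catalysed addition of alkyl propiolates to aldehydes, joined to the established acylation of zinc alkoxides by acyl chlorides. No ring is closed in this step. The new C5 stereocentre (S, syn to C6) is set by the ligand, which must deliver the alkynyl group to the Si face of the formyl group against the anti (Felkin–Anh) preference of the α-alkoxy aldehyde, so the step relies on reagent control. Site selectivity of the acylation is built into the substrate, because O5 is the only unprotected oxygen while O6 and O7 are locked in the acetonide, and acylation before any protic work-up means that the base-sensitive γ-hydroxy ynoate is never handled. Conjugate addition to 14 or 15 is not expected, since methylzinc and alkynylzinc species do not add in a 1,4-sense without copper, and 14 is the limiting component so that the excess zinc alkoxide outcompetes residual alkynylzinc for it.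

Step 9
Reactants: 17 methyl (4S)-4-{[(2E,4E,6S)-4,6-dimethyldodeca-2,4-dienoyl]oxy}-4-[(4S)-2,2-dimethyl-1,3-dioxolan-4-yl]but-2-ynoate
Product: 18 methyl (2Z,4S)-4-{[(2E,4E,6S)-4,6-dimethyldodeca-2,4-dienoyl]oxy}-4-[(4S)-2,2-dimethyl-1,3-dioxolan-4-yl]but-2-enoate
Conditions: H2 (1 atm), 5% Pd/CaCO3 poisoned with Pb(OAc)2 (Lindlar catalyst), quinoline, EtOAc, rt; stopped after one equivalent of H2
Reagents that add atoms: none
Why: Lindlar semihydrogenation delivers both hydrogens syn to the alkyne on the poisoned palladium surface to give the Z-enoate, while the conjugated E,E-dienoate binds far more weakly than an alkyne and should stay untouched.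

Step 10
Reactants: 18 methyl (2Z,4S)-4-{[(2E,4E,6S)-4,6-dimethyldodeca-2,4-dienoyl]oxy}-4-[(4S)-2,2-dimethyl-1,3-dioxolan-4-yl]but-2-enoate
Product: 20 (2S,3S)-2-(hydroxymethyl)-6-oxo-3,6-dihydro-2H-pyran-3-yl (2E,4E,6S)-4,6-dimethyldodeca-2,4-dienoate, via diol ester 19 (not isolated)
Conditions: TFA/H2O (9:1), CH2Cl2, 0 °C → rt; concentrated from toluene
Reagents that add atoms: none
Why: Acid hydrolysis of the isopropylidene acetal frees O6 and O7, and O6, held next to the ester by the Z-alkene, should close the six-membered lactone by acid-catalysed transesterification (6-exo-trig, loss of methanol) faster than the seven-membered closure through O7 or acyl migration, which is slow in acid.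

Step 11
Reactants: 20 (2S,3S)-2-(hydroxymethyl)-6-oxo-3,6-dihydro-2H-pyran-3-yl (2E,4E,6S)-4,6-dimethyldodeca-2,4-dienoate; 21 tert-butyl (triphenylphosphoranylidene)acetate
Product: 23 tert-butyl (2E)-3-[(2S,3S)-3-{[(2E,4E,6S)-4,6-dimethyldodeca-2,4-dienoyl]oxy}-6-oxo-3,6-dihydro-2H-pyran-2-yl]prop-2-enoate, via lactone aldehyde 22 (not isolated)
Conditions: Dess–Martin periodinane (1.3 equiv), CH2Cl2, 0 °C → rt; then 21 (2.5 equiv), 0 °C → rt
Reagents that add atoms: none
Why: Dess–Martin oxidation gives the C7 aldehyde without base, and the stabilised ylide added to the same flask should olefinate it at once with E selectivity (one-pot oxidation–Wittig reaction), which keeps the lifetime of the β-acyloxy aldehyde short and so limits elimination of the C5 dienoate and epimerisation at C6.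

Step 12
Reactants: 23 tert-butyl (2E)-3-[(2S,3S)-3-{[(2E,4E,6S)-4,6-dimethyldodeca-2,4-dienoyl]oxy}-6-oxo-3,6-dihydro-2H-pyran-2-yl]prop-2-enoate
Product: 24 (2E)-3-[(2S,3S)-3-{[(2E,4E,6S)-4,6-dimethyldodeca-2,4-dienoyl]oxy}-6-oxo-3,6-dihydro-2H-pyran-2-yl]prop-2-enoic acid (CNP0161231.2)
Conditions: TFA/CH2Cl2 (1:4), 0 °C → rt; evaporated
Reagents that add atoms: none
Why: Acidolysis of the tert-butyl ester by alkyl–oxygen cleavage (AAL1, loss of 2-methylpropene) frees the acid under conditions that the lactone, the dienoate ester and both ring stereocentres tolerate, and it avoids base, to which the C6 hydrogen (γ to the new enoate) is sensitive.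

Compound list
1 | 5,6-O-isopropylidene-L-gulono-1,4-lactone, (3S,4R,5S)-5-[(4S)-2,2-dimethyl-1,3-dioxolan-4-yl]-3,4-dihydroxyoxolan-2-one | O=C1[C@@H](O)[C@@H](O)[C@@H]([C@@H]2COC(C)(C)O2)O1 | starting material
2 | (1R)-1-[(4S)-2,2-dimethyl-1,3-dioxolan-4-yl]-2-oxoethyl oxoacetate (glyoxylate ester) | O=CC(=O)O[C@@H](C=O)[C@@H]1COC(C)(C)O1 | intermediate (not isolated)
3 | 3,4-O-isopropylidene-L-threose, (2R)-2-[(4S)-2,2-dimethyl-1,3-dioxolan-4-yl]-2-hydroxyacetaldehyde | O[C@@H](C=O)[C@@H]1COC(C)(C)O1 | intermediate (not isolated)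
4 | (S)-2,2-dimethyl-1,3-dioxolane-4-carbaldehyde | CC1(C)O[C@H](C=O)CO1 | intermediate
5 | (R)-3-bromo-2-methylpropan-1-ol | C[C@H](CO)CBr | starting material
6 | pentylmagnesium bromide | CCCCC[Mg]Br | starting material
7 | (S)-2-methyloctan-1-ol | CCCCCC[C@H](C)CO | intermediate
8 | (S)-2-methyloctanal | CCCCCC[C@H](C)C=O | intermediate
9 | 2-(triphenylphosphoranylidene)propanal | CC(C=O)=P(c1ccccc1)(c1ccccc1)c1ccccc1 | starting material
10 | (2E,4S)-2,4-dimethyldec-2-enal | CCCCCC[C@H](C)/C=C(C)/C=O | intermediate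
11 | triethyl phosphonoacetate | CCOC(=O)CP(=O)(OCC)OCC | starting material
12 | ethyl (2E,4E,6S)-4,6-dimethyldodeca-2,4-dienoate | CCCCCC[C@H](C)/C=C(C)/C=C/C(=O)OCC | intermediate
13 | (2E,4E,6S)-4,6-dimethyldodeca-2,4-dienoic acid | CCCCCC[C@H](C)/C=C(C)/C=C/C(=O)O | intermediate
14 | (2E,4E,6S)-4,6-dimethyldodeca-2,4-dienoyl chloride | CCCCCC[C@H](C)/C=C(C)/C=C/C(Cl)=O | intermediate
15 | methyl propiolate | C#CC(=O)OC | starting material
16 | methylzinc (1S)-1-[(4S)-2,2-dimethyl-1,3-dioxolan-4-yl]-4-methoxy-4-oxobut-2-yn-1-olate | C[Zn]O[C@H]([C@@H]1COC(C)(C)O1)C#CC(=O)OC | intermediate (not isolated)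
17 | methyl (4S)-4-{[(2E,4E,6S)-4,6-dimethyldodeca-2,4-dienoyl]oxy}-4-[(4S)-2,2-dimethyl-1,3-dioxolan-4-yl]but-2-ynoate | CCCCCC[C@H](C)/C=C(C)/C=C/C(=O)O[C@H]([C@@H]1COC(C)(C)O1)C#CC(=O)OC | intermediate
18 | methyl (2Z,4S)-4-{[(2E,4E,6S)-4,6-dimethyldodeca-2,4-dienoyl]oxy}-4-[(4S)-2,2-dimethyl-1,3-dioxolan-4-yl]but-2-enoate | CCCCCC[C@H](C)/C=C(C)/C=C/C(=O)O[C@H]([C@@H]1COC(C)(C)O1)/C=C\C(=O)OC | intermediate
19 | methyl (2Z,4S,5S)-4-{[(2E,4E,6S)-4,6-dimethyldodeca-2,4-dienoyl]oxy}-5,6-dihydroxyhex-2-enoate | CCCCCC[C@H](C)/C=C(C)/C=C/C(=O)O[C@H]([C@@H](O)CO)/C=C\C(=O)OC | intermediate (not isolated)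
20 | (2S,3S)-2-(hydroxymethyl)-6-oxo-3,6-dihydro-2H-pyran-3-yl (2E,4E,6S)-4,6-dimethyldodeca-2,4-dienoate | CCCCCC[C@H](C)/C=C(C)/C=C/C(=O)O[C@H]1C=CC(=O)O[C@H]1CO | intermediate
21 | tert-butyl (triphenylphosphoranylidene)acetate | CC(C)(C)OC(=O)C=P(c1ccccc1)(c1ccccc1)c1ccccc1 | starting material
22 | (2R,3S)-2-formyl-6-oxo-3,6-dihydro-2H-pyran-3-yl (2E,4E,6S)-4,6-dimethyldodeca-2,4-dienoate | CCCCCC[C@H](C)/C=C(C)/C=C/C(=O)O[C@H]1C=CC(=O)O[C@H]1C=O | intermediate (not isolated)
23 | tert-butyl (2E)-3-[(2S,3S)-3-{[(2E,4E,6S)-4,6-dimethyldodeca-2,4-dienoyl]oxy}-6-oxo-3,6-dihydro-2H-pyran-2-yl]prop-2-enoate | CCCCCC[C@H](C)/C=C(C)/C=C/C(=O)O[C@H]1C=CC(=O)O[C@H]1/C=C/C(=O)OC(C)(C)C | intermediate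
24 | (2E)-3-[(2S,3S)-3-{[(2E,4E,6S)-4,6-dimethyldodeca-2,4-dienoyl]oxy}-6-oxo-3,6-dihydro-2H-pyran-2-yl]prop-2-enoic acid | CCCCCC[C@H](C)/C=C(C)/C=C/C(=O)O[C@H]1C=CC(=O)O[C@H]1/C=C/C(=O)O | target

Total step count: 12.
Longest linear sequence: 11 steps (from 5 to 24 through steps 2–12).

Steps most likely to fail

Step 8. The process at risk is facial control: the ligand may not overturn the intrinsic anti bias of the α-alkoxy aldehyde, or acylation of the alkoxide may lag behind side reactions of the acid chloride. The fallback uses the bias instead of opposing it and sets out from 4 and 15. The same zinc alkynylation with the antipodal (R,R)-ProPhenol, now matched with the substrate and quenched with aqueous NH4Cl, should give the anti alcohol methyl (4R)-4-[(4S)-2,2-dimethyl-1,3-dioxolan-4-yl]-4-hydroxybut-2-ynoate F1. Mitsunobu esterification of F1 with acid 13 (PPh3, DIAD, toluene, −20 → 0 °C, betaine preformed) then installs the dienoate with inversion at C5 and comes back to the route at 17.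

Step 11. The process at risk is base-triggered loss of the C5 dienoate from aldehyde 22 (E1cB elimination towards a 2-pyranone) or epimerisation at C6 under the phosphorane. The fallback replaces the carbanion olefination and sets out from 20. After the Dess–Martin oxidation, crude 22 is methylenated under non-basic Takai–Lombardo conditions (Zn, CH2Br2, TiCl4, THF/CH2Cl2, 0 °C) to (2S,3S)-2-ethenyl-6-oxo-3,6-dihydro-2H-pyran-3-yl (2E,4E,6S)-4,6-dimethyldodeca-2,4-dienoate F2. Cross-metathesis of F2 with tert-butyl acrylate (second-generation Hoveyda–Grubbs catalyst, CH2Cl2, 40 °C) comes back to the route at 23.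

Step 10. The process at risk is slow transesterification after acetal hydrolysis, which would give the dienoyl group time to migrate from O5 to O6 or O7, with γ-lactone formation through the vacated O5. The fallback changes the ring closure to lactonisation of a free acid and sets out from 4 and 14. Step 8 is run with tert-butyl propiolate in place of 15, giving through the alkoxide methylzinc (1S)-4-tert-butoxy-1-[(4S)-2,2-dimethyl-1,3-dioxolan-4-yl]-4-oxobut-2-yn-1-olate F3 the ester tert-butyl (4S)-4-{[(2E,4E,6S)-4,6-dimethyldodeca-2,4-dienoyl]oxy}-4-[(4S)-2,2-dimethyl-1,3-dioxolan-4-yl]but-2-ynoate F4. Lindlar semihydrogenation gives tert-butyl (2Z,4S)-4-{[(2E,4E,6S)-4,6-dimethyldodeca-2,4-dienoyl]oxy}-4-[(4S)-2,2-dimethyl-1,3-dioxolan-4-yl]but-2-enoate F5. TFA/H2O then removes the acetonide and the tert-butyl group together, and the dihydroxy acid (2Z,4S,5S)-4-{[(2E,4E,6S)-4,6-dimethyldodeca-2,4-dienoyl]oxy}-5,6-dihydroxyhex-2-enoic acid F6 should close to 20, where the route is rejoined, either in the acid itself or with EDC·HCl in CH2Cl2 at 0 °C.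

Further compounds
F1 | step 8 | methyl (4R)-4-[(4S)-2,2-dimethyl-1,3-dioxolan-4-yl]-4-hydroxybut-2-ynoate | O[C@@H]([C@@H]1COC(C)(C)O1)C#CC(=O)OC
F2 | step 11 | (2S,3S)-2-ethenyl-6-oxo-3,6-dihydro-2H-pyran-3-yl (2E,4E,6S)-4,6-dimethyldodeca-2,4-dienoate | CCCCCC[C@H](C)/C=C(C)/C=C/C(=O)O[C@H]1C=CC(=O)O[C@H]1C=C
F3 | step 10 | methylzinc (1S)-4-tert-butoxy-1-[(4S)-2,2-dimethyl-1,3-dioxolan-4-yl]-4-oxobut-2-yn-1-olate | C[Zn]O[C@H]([C@@H]1COC(C)(C)O1)C#CC(=O)OC(C)(C)C
F4 | step 10 | tert-butyl (4S)-4-{[(2E,4E,6S)-4,6-dimethyldodeca-2,4-dienoyl]oxy}-4-[(4S)-2,2-dimethyl-1,3-dioxolan-4-yl]but-2-ynoate | CCCCCC[C@H](C)/C=C(C)/C=C/C(=O)O[C@H]([C@@H]1COC(C)(C)O1)C#CC(=O)OC(C)(C)C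
F5 | step 10 | tert-butyl (2Z,4S)-4-{[(2E,4E,6S)-4,6-dimethyldodeca-2,4-dienoyl]oxy}-4-[(4S)-2,2-dimethyl-1,3-dioxolan-4-yl]but-2-enoate | CCCCCC[C@H](C)/C=C(C)/C=C/C(=O)O[C@H]([C@@H]1COC(C)(C)O1)/C=C\C(=O)OC(C)(C)C
F6 | step 10 | (2Z,4S,5S)-4-{[(2E,4E,6S)-4,6-dimethyldodeca-2,4-dienoyl]oxy}-5,6-dihydroxyhex-2-enoic acid | CCCCCC[C@H](C)/C=C(C)/C=C/C(=O)O[C@H]([C@@H](O)CO)/C=C\C(=O)O
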